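## Retrosynthetic overview

- The p-quinone is unmasked last, by Teuber (Fremy's salt) oxidation of a 2-methoxy-6-alkylphenol; the acetate goes on before the phenol is freed from its benzyl ether.
- The ArCH2–CH(O) bond comes from copper-catalysed opening of (R)-2-undecyloxirane by the Grignard reagent of O-benzyl-6-bromoguaiacol.
- The epoxide comes from (R)-1-chlorotridecan-2-ol, made by ketoreductase reduction of achiral 1-chlorotridecan-2-one; this sets the only stereocentre.
- The chloroketone comes from undecylmagnesium bromide and 2-chloro-N-methoxy-N-methylacetamide.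
- Rings: the six-membered carbocycle is bought as the arene and never built; the only ring formed is the oxirane (step 3), which is opened again in step 5.

Assumption: the ketoreductase in step 2 is chosen by a short screen of a commercial panel; a Prelog-type alcohol dehydrogenase is assumed, which gives the (R)-alcohol from chloromethyl ketones because CH2Cl outranks the alkyl chain in the CIP order.

## Route

Step 1
Reactants: 1 1-bromoundecane; 2 2-chloro-N-methoxy-N-methylacetamide
Product: 5 1-chlorotridecan-2-one, via undecylmagnesium bromide 3 (not isolated), via magnesium hemiaminal chelate 4 (not isolated)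
Conditions: Mg, I2 (cat.), THF, reflux; then add to 2 in THF, −10 → 0 °C; cold 1 M HCl
Reagents that add atoms: none
Why: Grignard formation followed by Weinreb ketone synthesis, in which the chelated tetrahedral adduct survives until acidic work-up, so neither over-addition nor attack on the primary chloride competes at 0 °C.

Step 2
Reactants: 5 1-chlorotridecan-2-one
Product: 6 (2R)-1-chlorotridecan-2-ol
Conditions: ketoreductase (NADH-dependent alcohol dehydrogenase, Prelog-type, e.g. Rhodococcus ruber ADH-A), NAD+ (cat.), iPrOH (20% v/v), KPi buffer pH 7.0, 30 °C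
Reagents that add atoms: none
Why: Enzymatic asymmetric ketone reduction, in which the ketoreductase binds the small CH2Cl and the long alkyl chain in different pockets and delivers hydride from NADH to one face only, giving the (R)-chlorohydrin while isopropanol recycles the cofactor.

Step 3
Reactants: 6 (2R)-1-chlorotridecan-2-ol
Product: 7 (2R)-2-undecyloxirane
Conditions: KOH, MeOH, 0 °C → rt
Reagents that add atoms: none
Why: Intramolecular Williamson etherification (halohydrin to epoxide), in which the alkoxide displaces the primary chloride at C1, so the C2 stereocentre is untouched and stays (R).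

Step 4
Reactants: 8 2-bromo-6-methoxyphenol
Product: 9 2-(benzyloxy)-1-bromo-3-methoxybenzene
Conditions: BnBr, K2CO3, DMF, rt → 50 °C
Reagents that add atoms: benzyl bromide, BrCc1ccccc1
Why: Williamson O-benzylation of the phenol, giving an ether that tolerates Grignard chemistry and is later removed by neutral hydrogenolysis beside the acetate.

Step 5
Reactants: 9 2-(benzyloxy)-1-bromo-3-methoxybenzene (1.5 equiv); 7 (2R)-2-undecyloxirane
Product: 11 (2R)-1-[2-(benzyloxy)-3-methoxyphenyl]tridecan-2-ol, via arylmagnesium bromide 10 (not isolated)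
Conditions: Mg, I2 (cat.), THF, reflux; CuI (10 mol%), then 7, THF, −40 → 0 °C; cold 1 M HCl
Reagents that add atoms: none
Why: Copper-catalysed SN2 opening of a terminal epoxide by an aryl Grignard reagent at the unsubstituted carbon, so the C–O bond at the stereocentre is not broken and (R) is kept (CH2O becomes CH2Ar with the same CIP rank).

Step 6
Reactants: 11 (2R)-1-[2-(benzyloxy)-3-methoxyphenyl]tridecan-2-ol
Product: 12 (2R)-1-[2-(benzyloxy)-3-methoxyphenyl]tridecan-2-yl acetate
Conditions: Ac2O, pyridine, DMAP (cat.), CH2Cl2, rt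
Reagents that add atoms: acetic anhydride, CC(=O)OC(C)=O
Why: DMAP-catalysed O-acylation of the secondary alcohol, which leaves the C–O bond and therefore the configuration intact.

Step 7
Reactants: 12 (2R)-1-[2-(benzyloxy)-3-methoxyphenyl]tridecan-2-yl acetate
Product: 13 (2R)-1-(2-hydroxy-3-methoxyphenyl)tridecan-2-yl acetate
Conditions: H2 (1 atm), 10% Pd/C, EtOAc, rt
Reagents that add atoms: none
Why: Catalytic hydrogenolysis of the benzyl aryl ether under neutral conditions; the acetate sits on a homobenzylic, not benzylic, carbon and is not cleaved.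

Step 8
Reactants: 13 (2R)-1-(2-hydroxy-3-methoxyphenyl)tridecan-2-yl acetate
Product: 14 (2R)-1-(5-methoxy-3,6-dioxocyclohexa-1,4-dien-1-yl)tridecan-2-yl acetate
Conditions: Fremy's salt (2.5 equiv), aq. KH2PO4, Aliquat 336 (cat.), CH2Cl2/H2O, rt
Reagents that add atoms: potassium nitrosodisulfonate (Fremy's salt), [K+].[K+].[O]N(S(=O)(=O)[O-])S(=O)(=O)[O-]
Why: Teuber oxidation, in which one equivalent of the nitroxyl radical forms the phenoxyl radical and a second adds at the free para position and collapses to the p-quinone under near-neutral conditions that spare the acetate and the stereocentre.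

## Compound list

1 | 1-bromoundecane | CCCCCCCCCCCBr | starting material
2 | 2-chloro-N-methoxy-N-methylacetamide | CON(C)C(=O)CCl | starting material
3 | undecylmagnesium bromide | CCCCCCCCCCC[Mg]Br | intermediate (not isolated)
4 | bromomagnesium 1-chloro-2-[methoxy(methyl)amino]tridecan-2-olate (magnesium hemiaminal chelate) | CCCCCCCCCCCC(CCl)(O[Mg]Br)N(C)OC | intermediate (not isolated)
5 | 1-chlorotridecan-2-one | CCCCCCCCCCCC(=O)CCl | intermediate
6 | (2R)-1-chlorotridecan-2-ol | CCCCCCCCCCC[C@H](CCl)O | intermediate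
7 | (2R)-2-undecyloxirane | CCCCCCCCCCC[C@@H]1CO1 | intermediate
8 | 2-bromo-6-methoxyphenol | COc1cccc(Br)c1O | starting material
9 | 2-(benzyloxy)-1-bromo-3-methoxybenzene | COc1cccc(Br)c1OCc1ccccc1 | intermediate
10 | [2-(benzyloxy)-3-methoxyphenyl]magnesium bromide | COc1cccc([Mg]Br)c1OCc1ccccc1 | intermediate (not isolated)
11 | (2R)-1-[2-(benzyloxy)-3-methoxyphenyl]tridecan-2-ol | CCCCCCCCCCC[C@H](Cc1cccc(OC)c1OCc1ccccc1)O | intermediate
12 | (2R)-1-[2-(benzyloxy)-3-methoxyphenyl]tridecan-2-yl acetate | CCCCCCCCCCC[C@H](Cc1cccc(OC)c1OCc1ccccc1)OC(C)=O | intermediate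
13 | (2R)-1-(2-hydroxy-3-methoxyphenyl)tridecan-2-yl acetate | CCCCCCCCCCC[C@H](Cc1cccc(OC)c1O)OC(C)=O | intermediate
14 | (2R)-1-(5-methoxy-3,6-dioxocyclohexa-1,4-dien-1-yl)tridecan-2-yl acetate | CCCCCCCCCCC[C@H](CC1=CC(=O)C=C(OC)C1=O)OC(C)=O | target

## Summary

Total step count: 8.
Longest linear sequence: 7 steps (1, 2, 3, 5, 6, 7, 8, from 1-bromoundecane); step 4 is a one-step side branch.

## Steps most likely to fail, with fallbacks

**Step 2.** The lipophilic, electrophilic chloroketone may be reduced too slowly or with too low ee by the enzymes on hand. The fallback moves the enzymatic reduction to an α-keto ester and reaches the epoxide through the 1,2-diol. It sets out from undecylmagnesium bromide 3 and comes back at epoxide 7. Compound 3 is added at −78 °C to excess diethyl oxalate F1 to give ethyl 2-oxotridecanoate F2. A ketoreductase selected for the (R)-alcohol (NADH, iPrOH recycling, buffer pH 7) reduces it to ethyl (2R)-2-hydroxytridecanoate F3. LiAlH4 in THF then gives (2R)-tridecane-1,2-diol F4, which is crystalline, so its ee can be raised by recrystallisation. Selective primary tosylation (TsCl, Et3N, cat. Bu2SnO, CH2Cl2) gives (2R)-2-hydroxytridecyl 4-methylbenzenesulfonate F5, and K2CO3 in MeOH closes it to 7 without touching C2.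

**Step 5.** Magnesium insertion into the hindered, electron-rich bromide 9 may be sluggish, and bromohydrin formation can compete with the opening. The fallback drops the aryl bromide and the benzyl ether and makes the aryl anion by directed ortho-metalation. It sets out from epoxide 7 and comes back at phenol 13. Guaiacol F6 is protected (MOMCl, iPr2NEt, CH2Cl2) as 1-methoxy-2-(methoxymethoxy)benzene F7. n-BuLi in THF at 0 °C lithiates ortho to the OMOM group to give [3-methoxy-2-(methoxymethoxy)phenyl]lithium F8. With BF3·OEt2 at −78 °C this opens 7 at the terminal carbon to give (2R)-1-[3-methoxy-2-(methoxymethoxy)phenyl]tridecan-2-ol F9 after an aqueous HCl quench. Acetylation as in step 6 gives (2R)-1-[3-methoxy-2-(methoxymethoxy)phenyl]tridecan-2-yl acetate F10. Cleavage of the aryl MOM ether (TFA, CH2Cl2, a little water, 0 °C) then gives 13.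

**Step 8.** The Teuber oxidation depends on the quality of Fremy's salt and on phase transfer of a greasy phenol. The fallback carries the para oxygen from the start, so the last step is only a hydroquinone-to-quinone oxidation. It sets out from epoxide 7 and comes back at target 14. Dakin oxidation (H2O2, aq. NaOH, then acid) of 5-bromovanillin F11 gives 2-bromo-6-methoxybenzene-1,4-diol F12. Dibenzylation (BnBr, K2CO3, DMF, under N2) gives 2,5-bis(benzyloxy)-1-bromo-3-methoxybenzene F13. Its Grignard reagent, [2,5-bis(benzyloxy)-3-methoxyphenyl]magnesium bromide F14, opens 7 under the conditions of step 5 to give (2R)-1-[2,5-bis(benzyloxy)-3-methoxyphenyl]tridecan-2-ol F15. Acetylation gives (2R)-1-[2,5-bis(benzyloxy)-3-methoxyphenyl]tridecan-2-yl acetate F16. Hydrogenolysis (H2, Pd/C, EtOAc) gives (2R)-1-(2,5-dihydroxy-3-methoxyphenyl)tridecan-2-yl acetate F17. A laccase (Trametes versicolor, air, acetate buffer pH 5/EtOAc, rt) oxidises F17 to 14.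

## Further compounds

F1 | step 2 | diethyl oxalate | CCOC(=O)C(=O)OCC
F2 | step 2 | ethyl 2-oxotridecanoate | CCCCCCCCCCCC(=O)C(=O)OCC
F3 | step 2 | ethyl (2R)-2-hydroxytridecanoate | CCCCCCCCCCC[C@H](C(=O)OCC)O
F4 | step 2 | (2R)-tridecane-1,2-diol | CCCCCCCCCCC[C@H](CO)O
F5 | step 2 | (2R)-2-hydroxytridecyl 4-methylbenzenesulfonate | CCCCCCCCCCC[C@H](COS(=O)(=O)c1ccc(C)cc1)O
F6 | step 5 | guaiacol (2-methoxyphenol) | COc1ccccc1O
F7 | step 5 | 1-methoxy-2-(methoxymethoxy)benzene | COCOc1ccccc1OC
F8 | step 5 | [3-methoxy-2-(methoxymethoxy)phenyl]lithium | COCOc1c([Li])cccc1OC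
F9 | step 5 | (2R)-1-[3-methoxy-2-(methoxymethoxy)phenyl]tridecan-2-ol | CCCCCCCCCCC[C@H](Cc1cccc(OC)c1OCOC)O
F10 | step 5 | (2R)-1-[3-methoxy-2-(methoxymethoxy)phenyl]tridecan-2-yl acetate | CCCCCCCCCCC[C@H](Cc1cccc(OC)c1OCOC)OC(C)=O
F11 | step 8 | 5-bromovanillin (3-bromo-4-hydroxy-5-methoxybenzaldehyde) | COc1cc(C=O)cc(Br)c1O
F12 | step 8 | 2-bromo-6-methoxybenzene-1,4-diol | COc1cc(O)cc(Br)c1O
F13 | step 8 | 2,5-bis(benzyloxy)-1-bromo-3-methoxybenzene | COc1cc(OCc2ccccc2)cc(Br)c1OCc1ccccc1
F14 | step 8 | [2,5-bis(benzyloxy)-3-methoxyphenyl]magnesium bromide | COc1cc(OCc2ccccc2)cc([Mg]Br)c1OCc1ccccc1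
F15 | step 8 | (2R)-1-[2,5-bis(benzyloxy)-3-methoxyphenyl]tridecan-2-ol | CCCCCCCCCCC[C@H](Cc1cc(OCc2ccccc2)cc(OC)c1OCc1ccccc1)O
F16 | step 8 | (2R)-1-[2,5-bis(benzyloxy)-3-methoxyphenyl]tridecan-2-yl acetate | CCCCCCCCCCC[C@H](Cc1cc(OCc2ccccc2)cc(OC)c1OCc1ccccc1)OC(C)=O
F17 | step 8 | (2R)-1-(2,5-dihydroxy-3-methoxyphenyl)tridecan-2-yl acetate | CCCCCCCCCCC[C@H](Cc1cc(O)cc(OC)c1O)OC(C)=O
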